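**Retrosynthetic overview**
Ring D (O, C11Me2, C10H2, C9H2, C3, C2, C1', C2'; flavone numbering, C9 bonded to C3) contains a hidden 2,2-dimethylchroman. If C3 and C9 are removed and C2 is joined to C10, the six-membered ether ring O–C11–C10–C2–C1'–C2' remains.
Key disconnection: C2–C3 and C9–C10. The HC≡C unit of a ring A ethynyl ketone is inserted into the C2–C10 bond of a chroman-4-one enamine by [2+2] cycloaddition and opening of the fused cyclobutene.
Last disconnection: O1–C2 of ring C. A ring A phenol displaces the amine of the enaminone that the ring enlargement leaves behind.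
Ring order: rings A and B are bought, the chromanone ring is made in step 1, it is enlarged to ring D in step 8, and ring C is closed in step 10.

Key step: step 8

Remark: the target is taken exactly as drawn (oxocine ring D) and has no stereocentre. The stereocentres of 10 and 12 form racemic and are erased in steps 7 and 8. Atom labels in the Why lines follow flavone numbering.

**Route**

Step 1
Reactants: 1 resorcinol; 2 3-methylbut-2-enoic acid
Product: 3 7-hydroxy-2,2-dimethylchroman-4-one
Conditions: P2O5, MeSO3H, 70 °C
Reagents that add atoms: none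
Why: Friedel–Crafts acylation of resorcinol at C4 by the activated acid, followed in the same pot by oxa-Michael addition of the ortho phenol to the β,β-dimethyl enone, is the standard preparation of this known chromanone.

Step 2
Reactants: 3 7-hydroxy-2,2-dimethylchroman-4-one
Product: 4 7-(benzyloxy)-2,2-dimethylchroman-4-one
Conditions: BnBr, K2CO3, acetone, reflux
Reagents that add atoms: benzyl bromide, BrCc1ccccc1
Why: Williamson ether synthesis on the only phenol, under a base too weak to open the chromanone ring irreversibly.

Step 3
Reactants: 4 7-(benzyloxy)-2,2-dimethylchroman-4-one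
Product: 5 1-[7-(benzyloxy)-2,2-dimethyl-2H-chromen-4-yl]pyrrolidine
Conditions: pyrrolidine (6 equiv), TiCl4 (0.55 equiv), toluene, 0 °C to rt; filtered under N2, volatiles and all free pyrrolidine removed under high vacuum, used crude
Reagents that add atoms: pyrrolidine, C1CCNC1
Why: TiCl4-mediated enamine condensation, in which the amine-complexed TiCl4 acts as Lewis acid and irreversible water scavenger, overcomes the deactivation of the ketone by its ortho and para oxygen donors, and only one enamine regioisomer is possible because the sole α-hydrogens are on the CH2 next to CMe2.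

Step 4
Reactants: 6 2,4,6-trihydroxybenzaldehyde
Product: 7 2,6-dihydroxy-4-methoxybenzaldehyde
Conditions: Me2SO4 (1.0 equiv), K2CO3 (1.0 equiv), acetone, rt
Reagents that add atoms: dimethyl sulfate, COS(=O)(=O)OC
Why: O-methylation (Williamson type) with one equivalent of base and a hard methylating agent should fall on the 4-OH, which is para to the formyl group, the most acidic, and the only hydroxyl not held in an OH···O=C chelate.

Step 5
Reactants: 7 2,6-dihydroxy-4-methoxybenzaldehyde
Product: 8 2,6-bis(benzyloxy)-4-methoxybenzaldehyde
Conditions: BnBr (2.4 equiv), K2CO3, DMF, 60 °C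
Reagents that add atoms: benzyl bromide, BrCc1ccccc1
Why: Williamson ether synthesis in warm DMF breaks the chelate and benzylates both equivalent ortho phenols, while the aldehyde and the methyl ether are inert.

Step 6
Reactants: 8 2,6-bis(benzyloxy)-4-methoxybenzaldehyde; 9 ethynylmagnesium bromide
Product: 10 1-[2,6-bis(benzyloxy)-4-methoxyphenyl]prop-2-yn-1-ol (racemic)
Conditions: THF, 0 °C; sat. aq NH4Cl
Reagents that add atoms: none
Why: Grignard 1,2-addition of a slim sp nucleophile to the flanked aldehyde gives a carbinol centre that is uncontrolled (racemic), which does not matter because step 7 removes it.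

Step 7
Reactants: 10 1-[2,6-bis(benzyloxy)-4-methoxyphenyl]prop-2-yn-1-ol
Product: 11 1-[2,6-bis(benzyloxy)-4-methoxyphenyl]prop-2-yn-1-one
Conditions: activated MnO2, CH2Cl2, rt; used promptly
Reagents that add atoms: none
Why: MnO2 oxidation of a benzylic and propargylic alcohol runs under neutral heterogeneous conditions, so this very electron-rich carbinol neither ionises nor undergoes Meyer–Schuster rearrangement, and the benzyl ethers and the terminal alkyne are untouched.

Step 8
Reactants: 5 1-[7-(benzyloxy)-2,2-dimethyl-2H-chromen-4-yl]pyrrolidine; 11 1-[2,6-bis(benzyloxy)-4-methoxyphenyl]prop-2-yn-1-one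
Product: 13 ring D dienaminone [(3Z,5Z)-9-(benzyloxy)-2,2-dimethyl-6-(pyrrolidin-1-yl)-2H-1-benzoxocin-5-yl][2,6-bis(benzyloxy)-4-methoxyphenyl]methanone, via cis-fused cyclobutene 12 (not isolated)
Conditions: dry toluene, N2, 0 °C to rt, then 90 °C; chromatography on basic alumina
Reagents that add atoms: none
Why: The nucleophilic enamine carbon C10 of 5 adds to the unsubstituted alkyne terminus C9 of 11, and the allenolate carbon C3 then closes on the iminium carbon C2 (4-exo-trig at the iminium) to give the cis-fused cyclobutene 12. On heating, the donors on C2 (pyrrolidine, electron-rich ring B) and the aroyl acceptor on C3, which is vinylogously linked to C10, polarise the shared C2–C10 bond until it breaks, either heterolytically or by conrotatory opening followed by easy rotation about the push–pull C2=C3 bond, so the six-membered ether ring becomes ring D with both ring alkenes cis. This is the known two-carbon ring enlargement of cyclic ketone enamines with acetylenic esters and ketones, applied here to a chroman-4-one enamine, and ring D therefore arises by expansion of an existing ring and not by end-to-end closure of a medium ring. The two stereocentres of 12 (C2 and C10) can only be cis on a four/six ring fusion, form racemic, and both vanish in 13, which has no stereocentre. The regioselectivity needed is secured by polarity and size: C9 is the only electrophilic alkyne carbon and carries only hydrogen, so the neopentyl-like C10 can reach it, and the two ortho benzyloxy groups twist ring A out of conjugation and keep the ynone electron-poor. The chemoselectivity needed, ring closure ahead of C10–H to C3 proton transfer (which would stop at the open Michael dienamine), is favoured by the apolar aprotic solvent and by rigorous exclusion of free pyrrolidine and moisture.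

Step 9
Reactants: 13 ring D dienaminone
Product: 14 [(5Z)-9-hydroxy-2,2-dimethyl-6-(pyrrolidin-1-yl)-3,4-dihydro-2H-1-benzoxocin-5-yl](2,6-dihydroxy-4-methoxyphenyl)methanone
Conditions: H2 (1 atm), 10% Pd/C, EtOAc–EtOH, rt; filtered, concentrated
Reagents that add atoms: none
Why: Heterogeneous catalytic hydrogenation should saturate the cis-disubstituted C9=C10 alkene (as in the routine chromene-to-chroman reduction) and hydrogenolyse the three aryl benzyl ethers while sparing the tetrasubstituted vinylogous amide C2=C3, and doing this before any acid is used removes the allylic activation of the C11–O bond.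

Step 10
Reactants: 14 triol enaminone
Product: 15 cyclointegrin
Conditions: AcOH, 80 °C
Reagents that add atoms: none
Why: Chromone synthesis from an o-hydroxyaryl enaminone closes ring C, since a ring A phenol adds to the protonated enaminone at C2 (6-endo-trig oxa-Michael) and pyrrolidine is expelled; the two phenols are equivalent, so only one flavone can form, the other becomes the chelated 5-OH, and the saturated tertiary ether of ring D tolerates acetic acid.

**Compound list**
1 | resorcinol | Oc1cccc(O)c1 | starting material
2 | 3-methylbut-2-enoic acid | CC(C)=CC(=O)O | starting material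
3 | 7-hydroxy-2,2-dimethylchroman-4-one | CC1(C)CC(=O)c2ccc(O)cc2O1 | intermediate
4 | 7-(benzyloxy)-2,2-dimethylchroman-4-one | CC1(C)CC(=O)c2ccc(OCc3ccccc3)cc2O1 | intermediate
5 | 1-[7-(benzyloxy)-2,2-dimethyl-2H-chromen-4-yl]pyrrolidine | CC1(C)C=C(N2CCCC2)c2ccc(OCc3ccccc3)cc2O1 | intermediate
6 | 2,4,6-trihydroxybenzaldehyde | O=Cc1c(O)cc(O)cc1O | starting material
7 | 2,6-dihydroxy-4-methoxybenzaldehyde | COc1cc(O)c(C=O)c(O)c1 | intermediate
8 | 2,6-bis(benzyloxy)-4-methoxybenzaldehyde | COc1cc(OCc2ccccc2)c(C=O)c(OCc2ccccc2)c1 | intermediate
9 | ethynylmagnesium bromide | C#C[Mg]Br | starting material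
10 | 1-[2,6-bis(benzyloxy)-4-methoxyphenyl]prop-2-yn-1-ol (racemic, centre left undefined) | C#CC(O)c1c(OCc2ccccc2)cc(OC)cc1OCc1ccccc1 | intermediate
11 | 1-[2,6-bis(benzyloxy)-4-methoxyphenyl]prop-2-yn-1-one | C#CC(=O)c1c(OCc2ccccc2)cc(OC)cc1OCc1ccccc1 | intermediate
12 | [6-(benzyloxy)-3,3-dimethyl-8b-(pyrrolidin-1-yl)-2a,8b-dihydro-3H-cyclobuta[c]chromen-1-yl][2,6-bis(benzyloxy)-4-methoxyphenyl]methanone; cis ring fusion, H on C2a and pyrrolidinyl on C8b on the same face; racemic, one enantiomer drawn | CC1(C)Oc2cc(OCc3ccccc3)ccc2[C@]2(N3CCCC3)C(C(=O)c3c(OCc4ccccc4)cc(OC)cc3OCc3ccccc3)=C[C@H]12 | intermediate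
13 | [(3Z,5Z)-9-(benzyloxy)-2,2-dimethyl-6-(pyrrolidin-1-yl)-2H-1-benzoxocin-5-yl][2,6-bis(benzyloxy)-4-methoxyphenyl]methanone | CC1(C)/C=C\C(C(=O)c2c(OCc3ccccc3)cc(OC)cc2OCc2ccccc2)=C(N2CCCC2)/c2ccc(OCc3ccccc3)cc2O1 | intermediate
14 | [(5Z)-9-hydroxy-2,2-dimethyl-6-(pyrrolidin-1-yl)-3,4-dihydro-2H-1-benzoxocin-5-yl](2,6-dihydroxy-4-methoxyphenyl)methanone | CC1(C)CC\C(C(=O)c2c(O)cc(OC)cc2O)=C(N2CCCC2)/c2ccc(O)cc2O1 | intermediate
15 | cyclointegrin | COc1cc(O)c2c(=O)c3c(oc2c1)-c1ccc(O)cc1OC(C)(C)CC3 | target

**Step count**
Total steps: 10.
Longest linear sequence: 7 (steps 4, 5, 6, 7, 8, 9, 10).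

**Steps most likely to fail**

Step 8.
- Risk: proton transfer from C10–H to C3 inside the first-formed zwitterion may outrun the four-membered ring closure, because the iminium carbon is stabilised by the ortho and para oxygen donors of ring B.
- Risk: the addition itself may be slow, because C10 is neopentyl-like and the peri hydrogen twists the amine out of conjugation.
- Fallback (sets out from 4 and 11, comes back at 15): the nitrogen donor is replaced by a silyl enol ether, and the thermal reaction by acid catalysis with a separate fragmentation. Ketone 4 is treated with TBSOTf/Et3N (CH2Cl2, 0 °C) to give the tert-butyldimethylsilyl enol ether F1. This enters the known Tf2NH-catalysed [2+2] cycloaddition of silyl enol ethers with electron-poor alkynes, here with 11 (CH2Cl2, −78 °C), and gives the cis-fused siloxycyclobutene F2, with no basic site present to shuttle the proton. Bu4NF buffered with AcOH (THF, 0 °C) frees the cyclobutenolate. Its strain-driven vinylogous retro-aldol cleavage of C2–C10 leads to the stabilised 1,3-dicarbonyl enolate and, after protonation, to the ring-enlarged unsaturated 1,3-diketone F3. Hydrogenation (H2, Pd/C, EtOAc–EtOH) gives the saturated triol diketone F4. Warm AcOH with catalytic p-TsOH then closes ring C by cyclodehydration, as in the last stage of a Baker–Venkataraman flavone synthesis, to give 15.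

Step 9.
- Risk: hydrogenolytic cleavage of the tertiary allylic C11–O bond may occur before the hindered C9=C10 alkene is saturated.
- Risk: the push–pull alkene may be over-reduced.
- Risk: the debenzylation may stall if early ring C closure releases amine onto the catalyst.
- Fallback (sets out from 13, comes back at 14): the two tasks are separated. Diimide, generated from 2-nitrobenzenesulfonohydrazide and Et3N (CH2Cl2, rt), transfers H2 to C9=C10 in a concerted way that cannot touch C–O bonds or the polarised C2=C3 bond, and gives the tri-O-benzyl dihydro enaminone F5. Its ether is no longer allylic, so ordinary hydrogenolysis (H2, Pd/C, EtOH) then removes only the benzyl groups and gives 14.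

Step 3.
- Risk: condensation of the donor-deactivated ketone may be incomplete.
- Risk: the amine may trigger reversible retro-oxa-Michael opening of the heterocycle.
- Risk: the enamine may hydrolyse during isolation.
- Risk: free pyrrolidine may be carried over and consume the ynone in step 8.
- Fallback (sets out from 4, comes back at 5): the C–N bond is made by cross-coupling instead of condensation. Kinetic enolisation with KN(SiMe3)2 and trapping with PhNTf2 (THF, −78 °C) gives the enol triflate F6. The known Buchwald–Hartwig-type amination of alkenyl triflates (Pd2(dba)3, BINAP, pyrrolidine 1.1 equiv, NaOtBu, toluene, 80 °C) converts it into enamine 5 under anhydrous conditions with almost no excess amine.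

**Further compounds**
F1 | step 8 | {[7-(benzyloxy)-2,2-dimethyl-2H-chromen-4-yl]oxy}(tert-butyl)dimethylsilane | CC1(C)C=C(O[Si](C)(C)C(C)(C)C)c2ccc(OCc3ccccc3)cc2O1
F2 | step 8 | [6-(benzyloxy)-8b-{[tert-butyl(dimethyl)silyl]oxy}-3,3-dimethyl-2a,8b-dihydro-3H-cyclobuta[c]chromen-1-yl][2,6-bis(benzyloxy)-4-methoxyphenyl]methanone (cis-fused, racemic, one enantiomer drawn) | CC1(C)Oc2cc(OCc3ccccc3)ccc2[C@]2(O[Si](C)(C)C(C)(C)C)C(C(=O)c3c(OCc4ccccc4)cc(OC)cc3OCc3ccccc3)=C[C@H]12
F3 | step 8 | (3Z)-9-(benzyloxy)-5-[2,6-bis(benzyloxy)-4-methoxybenzoyl]-2,2-dimethyl-2H-1-benzoxocin-6(5H)-one (diketo tautomer drawn, C5 configurationally labile) | CC1(C)/C=C\C(C(=O)c2c(OCc3ccccc3)cc(OC)cc2OCc2ccccc2)C(=O)c2ccc(OCc3ccccc3)cc2O1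
F4 | step 8 | 5-(2,6-dihydroxy-4-methoxybenzoyl)-9-hydroxy-2,2-dimethyl-3,4-dihydro-2H-1-benzoxocin-6(5H)-one (diketo tautomer drawn, C5 configurationally labile) | CC1(C)CCC(C(=O)c2c(O)cc(OC)cc2O)C(=O)c2ccc(O)cc2O1
F5 | step 9 | [(5Z)-9-(benzyloxy)-2,2-dimethyl-6-(pyrrolidin-1-yl)-3,4-dihydro-2H-1-benzoxocin-5-yl][2,6-bis(benzyloxy)-4-methoxyphenyl]methanone | CC1(C)CC\C(C(=O)c2c(OCc3ccccc3)cc(OC)cc2OCc2ccccc2)=C(N2CCCC2)/c2ccc(OCc3ccccc3)cc2O1
F6 | step 3 | 7-(benzyloxy)-2,2-dimethyl-2H-chromen-4-yl trifluoromethanesulfonate | CC1(C)C=C(OS(=O)(=O)C(F)(F)F)c2ccc(OCc3ccccc3)cc2O1
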